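**Plan**

- Target: (5R)-1-(3,4-dihydroxyphenyl)-5-hydroxy-7-(4-hydroxy-3-methoxyphenyl)heptan-3-one, chain numbered from C1 (on catechol ring B) to C7 (on guaiacyl ring A).
- Enabling feature: C4H2–C5H(OH)–C6H2 is the intact three-carbon frame of epichlorohydrin. It lies between the C3 carbonyl (an acyl anion once masked as a 1,3-dithiane) and C7, which is benzylic to ring A (a benzyl nucleophile).
- Retrosynthesis: remove the three benzyl ethers and the dithiane mask, then cut C3–C4 and C6–C7 to reach a 2-(2-arylethyl)-1,3-dithiane, (S)-epichlorohydrin and a benzylic Grignard reagent.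
- Forward: the dithiane arm takes three steps and the Grignard arm two. The chain is joined in one flask, C3–C4 first (dithiane anion on the oxirane), then C6–C7 (Grignard/CuI on the re-formed oxirane). No ring is built.
- Stereochemistry: the only stereocentre, C5, is bought with (S)-epichlorohydrin. Its C–O bond is never broken and it ends as 5R.

Key step: step 6

Assumption: [4-(benzyloxy)-3-methoxyphenyl]methanol is purchased as such, and all phenols are carried as benzyl ethers until the last step.

Step 1
Reactants: 1 3-(3,4-dihydroxyphenyl)propanoic acid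
Product: 2 benzyl 3-[3,4-bis(benzyloxy)phenyl]propanoate
Conditions: BnBr (3.5 equiv), K2CO3 (4 equiv), DMF, 60 °C, N2
Reagents that add atoms: benzyl bromide, BrCc1ccccc1
Why: Threefold SN2 O-alkylation (Williamson etherification of both phenols plus esterification of the carboxylate) under K2CO3 should cap every acidic OH in one operation, with air excluded so that the catechol is not oxidised before it is alkylated.

Step 2
Reactants: 2 benzyl 3-[3,4-bis(benzyloxy)phenyl]propanoate
Product: 3 3-[3,4-bis(benzyloxy)phenyl]propanal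
Conditions: i-Bu2AlH (1.1 equiv), CH2Cl2, −78 °C; MeOH quench, then aq. potassium sodium tartrate (KNaC4H4O6)
Reagents that add atoms: none
Why: Partial ester reduction with i-Bu2AlH relies on the tetrahedral aluminium hemiacetal being stable at −78 °C and collapsing to the aldehyde only on work-up, and aryl benzyl ethers are inert to the hydride.

Step 3
Reactants: 3 3-[3,4-bis(benzyloxy)phenyl]propanal; 4 propane-1,3-dithiol
Product: 5 2-{2-[3,4-bis(benzyloxy)phenyl]ethyl}-1,3-dithiane
Conditions: 4 (1.1 equiv), BF3·OEt2 (0.2 equiv), CH2Cl2, 0 °C → rt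
Reagents that add atoms: none
Why: Lewis-acid-catalysed thioacetalisation of an unhindered aliphatic aldehyde with a 1,3-dithiol is fast at 0 °C, and substoichiometric BF3·OEt2 with a short contact time should leave the aryl benzyl ethers untouched.

Step 4
Reactants: 6 [4-(benzyloxy)-3-methoxyphenyl]methanol
Product: 7 1-(benzyloxy)-4-(chloromethyl)-2-methoxybenzene
Conditions: SOCl2 (1.2 equiv), CH2Cl2, 0 °C → rt; strip with toluene, use crude
Reagents that add atoms: thionyl chloride, O=S(Cl)Cl
Why: Deoxychlorination with SOCl2 goes through the chlorosulfite of an electron-rich benzylic alcohol, which collapses to the chloride readily at 0 °C while the benzyl and methyl ethers survive.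

Step 5
Reactants: 7 1-(benzyloxy)-4-(chloromethyl)-2-methoxybenzene
Product: 8 [4-(benzyloxy)-3-methoxybenzyl]magnesium chloride (THF solution, titrated, used directly)
Conditions: Mg turnings (3 equiv, activated with a crystal of I2), THF, 0 °C, slow addition of dilute 7
Reagents that add atoms: magnesium, [Mg]
Why: Grignard formation by insertion of magnesium into the benzylic C–Cl bond is standard for alkoxy-substituted benzyl chlorides, and excess metal, low temperature and slow addition of a dilute solution keep the halide concentration low enough to suppress Wurtz coupling.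

Step 6
Reactants: 5 2-{2-[3,4-bis(benzyloxy)phenyl]ethyl}-1,3-dithiane; 9 (S)-epichlorohydrin; 8 [4-(benzyloxy)-3-methoxybenzyl]magnesium chloride
Product: 13 (2R)-4-[4-(benzyloxy)-3-methoxyphenyl]-1-(2-{2-[3,4-bis(benzyloxy)phenyl]ethyl}-1,3-dithian-2-yl)butan-2-ol, via lithiated dithiane 10 (not isolated), via chlorohydrin lithium alkoxide 11 (not isolated), via dithianylmethyl oxirane 12 (not isolated)
Conditions: n-BuLi (1.0 equiv), THF, −30 °C, 2 h; 9 (1.05 equiv), −78 → −20 °C, then 0 °C → rt; CuI (0.2 equiv), 8 (2 equiv), −30 → 0 °C; aq. NH4Cl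
Reagents that add atoms: none
Why: n-BuLi removes the C2–H of dithiane 5 (Corey–Seebach umpolung), and the acyl-anion equivalent 10 opens (S)-epichlorohydrin by SN2 attack at the unsubstituted oxirane carbon, forging C3–C4 and giving alkoxide 11. On warming, 11 displaces chloride in a 3-exo-tet closure to the transient terminal epoxide 12, whose CH2 is then attacked by the benzylic organocopper species formed from Grignard 8 and catalytic CuI, forging C6–C7 and consuming the oxirane so that no ring remains in 13. The closest known reaction type is the dithiane–epichlorohydrin linchpin coupling followed by copper-catalysed Grignard opening of a terminal epoxide. No new stereocentre is created: C5 is the carbinol carbon of 9 and its C–O bond is never broken, so the S descriptor of 9 becomes R in 13 only through the change in substituent priorities. The step needs the first nucleophile to attack the oxirane CH2 and not the C–Cl carbon, because direct chloride displacement would give the enantiomeric epoxide; the higher SN2 reactivity of the strained, unhindered oxirane terminus towards the soft, bulky dithiane anion at low temperature should secure this, and both later attacks fall on primary carbons for the same steric reason.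

Step 7
Reactants: 13 (2R)-4-[4-(benzyloxy)-3-methoxyphenyl]-1-(2-{2-[3,4-bis(benzyloxy)phenyl]ethyl}-1,3-dithian-2-yl)butan-2-ol
Product: 14 (5R)-7-[4-(benzyloxy)-3-methoxyphenyl]-1-[3,4-bis(benzyloxy)phenyl]-5-hydroxyheptan-3-one
Conditions: MeI (10 equiv), CaCO3 (5 equiv), MeCN/H2O (9:1), 45 °C
Reagents that add atoms: water, O
Why: In this alkylative thioacetal hydrolysis, S-methylation turns sulfur into a sulfonium leaving group, water captures the thionium ion and CaCO3 buffers the HI, so the ketone should be released under near-neutral, non-oxidising conditions that spare the electron-rich arenes, the benzyl ethers and the C5 carbinol.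

Step 8
Reactants: 14 (5R)-7-[4-(benzyloxy)-3-methoxyphenyl]-1-[3,4-bis(benzyloxy)phenyl]-5-hydroxyheptan-3-one
Product: 15 (5R)-1-(3,4-dihydroxyphenyl)-5-hydroxy-7-(4-hydroxy-3-methoxyphenyl)heptan-3-one
Conditions: H2 (1 atm), 10% Pd/C, EtOAc/MeOH, rt; filter and concentrate under N2
Reagents that add atoms: none
Why: Catalytic hydrogenolysis over Pd/C cleaves the three benzylic C–O bonds of the aryl benzyl ethers at room temperature without reducing the aliphatic ketone or the non-benzylic secondary alcohol, so C5 stays 5R.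

**Compound list**

1 | 3-(3,4-dihydroxyphenyl)propanoic acid (dihydrocaffeic acid) | OC(=O)CCc1ccc(O)c(O)c1 | starting material
2 | benzyl 3-[3,4-bis(benzyloxy)phenyl]propanoate | O=C(CCc1ccc(OCc2ccccc2)c(OCc2ccccc2)c1)OCc1ccccc1 | intermediate
3 | 3-[3,4-bis(benzyloxy)phenyl]propanal | O=CCCc1ccc(OCc2ccccc2)c(OCc2ccccc2)c1 | intermediate
4 | propane-1,3-dithiol | SCCCS | starting material
5 | 2-{2-[3,4-bis(benzyloxy)phenyl]ethyl}-1,3-dithiane | C1CSC(CCc2ccc(OCc3ccccc3)c(OCc3ccccc3)c2)SC1 | intermediate
6 | [4-(benzyloxy)-3-methoxyphenyl]methanol | COc1cc(CO)ccc1OCc1ccccc1 | starting material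
7 | 1-(benzyloxy)-4-(chloromethyl)-2-methoxybenzene | COc1cc(CCl)ccc1OCc1ccccc1 | intermediate
8 | [4-(benzyloxy)-3-methoxybenzyl]magnesium chloride | COc1cc(C[Mg]Cl)ccc1OCc1ccccc1 | intermediate
9 | (S)-epichlorohydrin, (2S)-2-(chloromethyl)oxirane | ClC[C@@H]1CO1 | starting material
10 | 2-lithio-2-{2-[3,4-bis(benzyloxy)phenyl]ethyl}-1,3-dithiane | [Li]C1(CCc2ccc(OCc3ccccc3)c(OCc3ccccc3)c2)SCCCS1 | intermediate
11 | lithium (2S)-1-chloro-3-(2-{2-[3,4-bis(benzyloxy)phenyl]ethyl}-1,3-dithian-2-yl)propan-2-olate | ClC[C@@H](O[Li])CC1(CCc2ccc(OCc3ccccc3)c(OCc3ccccc3)c2)SCCCS1 | intermediate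
12 | 2-{2-[3,4-bis(benzyloxy)phenyl]ethyl}-2-{[(2S)-oxiran-2-yl]methyl}-1,3-dithiane | C1CSC(CCc2ccc(OCc3ccccc3)c(OCc3ccccc3)c2)(C[C@H]2CO2)SC1 | intermediate
13 | (2R)-4-[4-(benzyloxy)-3-methoxyphenyl]-1-(2-{2-[3,4-bis(benzyloxy)phenyl]ethyl}-1,3-dithian-2-yl)butan-2-ol | COc1cc(CC[C@@H](O)CC2(CCc3ccc(OCc4ccccc4)c(OCc4ccccc4)c3)SCCCS2)ccc1OCc1ccccc1 | intermediate
14 | (5R)-7-[4-(benzyloxy)-3-methoxyphenyl]-1-[3,4-bis(benzyloxy)phenyl]-5-hydroxyheptan-3-one | COc1cc(CC[C@@H](O)CC(=O)CCc2ccc(OCc3ccccc3)c(OCc3ccccc3)c2)ccc1OCc1ccccc1 | intermediate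
15 | (5R)-1-(3,4-dihydroxyphenyl)-5-hydroxy-7-(4-hydroxy-3-methoxyphenyl)heptan-3-one | COc1cc(CC[C@@H](O)CC(=O)CCc2ccc(O)c(O)c2)ccc1O | target

**Step count**

Total: 8 steps. Longest linear sequence: 6 steps (steps 1, 2, 3, 6, 7, 8 from dihydrocaffeic acid); steps 4 and 5 form the convergent arm.

**Steps most likely to fail**

Step 6. The risk is loss of chemoselectivity in a crowded flask. The dithiane anion may displace chloride directly, which would erode enantiomeric purity. Oxirane re-closure may be incomplete when the Grignard reagent is added. The benzylic organocopper species may be lost to homocoupling or to binding by the thioacetal sulfur. The fallback sets out from 8 and 5 and returns at 13; it reverses the order of the two nucleophiles and separates the stages. Grignard 8 is added with CuI at −40 °C to (R)-epichlorohydrin (ClC[C@H]1CO1, the enantiomer required when the benzyl group is introduced first), which should give (2R)-4-[4-(benzyloxy)-3-methoxyphenyl]-1-chlorobutan-2-ol F1. NaOH in aqueous THF should close this to (2R)-2-{2-[4-(benzyloxy)-3-methoxyphenyl]ethyl}oxirane F2. Lithiated 5 (that is, 10; n-BuLi, THF/DMPU, −30 → 0 °C) then opens F2 at its CH2 to give 13.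

Step 5. The risk is Wurtz-type homocoupling of the electron-rich benzylic chloride during magnesium insertion, which would consume the halide as a bibenzyl. The fallback sets out from 7 and returns at 13; it replaces the organomagnesium by a sulfone-stabilised benzylic carbanion. Chloride 7 is treated with PhSO2Na in DMF to give 1-(benzyloxy)-2-methoxy-4-[(phenylsulfonyl)methyl]benzene F3. Deprotonation with n-BuLi in THF at −78 °C gives {[4-(benzyloxy)-3-methoxyphenyl](phenylsulfonyl)methyl}lithium F4. This anion opens epoxide 12 (obtained by stopping step 6 after oxirane closure and working up) in the presence of BF3·OEt2, giving (2R)-4-[4-(benzyloxy)-3-methoxyphenyl]-1-(2-{2-[3,4-bis(benzyloxy)phenyl]ethyl}-1,3-dithian-2-yl)-4-(phenylsulfonyl)butan-2-ol F5 as a mixture of epimers at the sulfone carbon, which does not matter. Reductive desulfonylation of the Julia type with sodium amalgam (Na/Hg), Na2HPO4 and MeOH should then deliver 13.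

Step 7. The risk is dehydration (β-elimination) or retro-aldol cleavage of the liberated β-hydroxy ketone during the slow, warm alkylative hydrolysis. The fallback sets out from 13 and returns at 14; it masks the C5 hydroxyl so that retro-aldol cleavage is impossible and the hydrolysis can be driven harder. Silylation of 13 (TBSOTf, 2,6-lutidine, CH2Cl2, 0 °C) should give tert-butyl{[(2R)-4-[4-(benzyloxy)-3-methoxyphenyl]-1-(2-{2-[3,4-bis(benzyloxy)phenyl]ethyl}-1,3-dithian-2-yl)butan-2-yl]oxy}dimethylsilane F6. Hydrolysis with MeI and CaCO3 in MeCN/H2O at 60 °C should give (5R)-7-[4-(benzyloxy)-3-methoxyphenyl]-1-[3,4-bis(benzyloxy)phenyl]-5-[(tert-butyldimethylsilyl)oxy]heptan-3-one F7. HF·pyridine in THF at 0 °C → rt then removes the silyl group to give 14.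

**Further compounds**

F1 | step 6 | (2R)-4-[4-(benzyloxy)-3-methoxyphenyl]-1-chlorobutan-2-ol | COc1cc(CC[C@@H](O)CCl)ccc1OCc1ccccc1
F2 | step 6 | (2R)-2-{2-[4-(benzyloxy)-3-methoxyphenyl]ethyl}oxirane | COc1cc(CC[C@@H]2CO2)ccc1OCc1ccccc1
F3 | step 5 | 1-(benzyloxy)-2-methoxy-4-[(phenylsulfonyl)methyl]benzene | COc1cc(CS(=O)(=O)c2ccccc2)ccc1OCc1ccccc1
F4 | step 5 | {[4-(benzyloxy)-3-methoxyphenyl](phenylsulfonyl)methyl}lithium | COc1cc(C([Li])S(=O)(=O)c2ccccc2)ccc1OCc1ccccc1
F5 | step 5 | (2R)-4-[4-(benzyloxy)-3-methoxyphenyl]-1-(2-{2-[3,4-bis(benzyloxy)phenyl]ethyl}-1,3-dithian-2-yl)-4-(phenylsulfonyl)butan-2-ol (both epimers at C4) | COc1cc(C(C[C@@H](O)CC2(CCc3ccc(OCc4ccccc4)c(OCc4ccccc4)c3)SCCCS2)S(=O)(=O)c2ccccc2)ccc1OCc1ccccc1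
F6 | step 7 | tert-butyl{[(2R)-4-[4-(benzyloxy)-3-methoxyphenyl]-1-(2-{2-[3,4-bis(benzyloxy)phenyl]ethyl}-1,3-dithian-2-yl)butan-2-yl]oxy}dimethylsilane | COc1cc(CC[C@@H](O[Si](C)(C)C(C)(C)C)CC2(CCc3ccc(OCc4ccccc4)c(OCc4ccccc4)c3)SCCCS2)ccc1OCc1ccccc1
F7 | step 7 | (5R)-7-[4-(benzyloxy)-3-methoxyphenyl]-1-[3,4-bis(benzyloxy)phenyl]-5-[(tert-butyldimethylsilyl)oxy]heptan-3-one | COc1cc(CC[C@@H](O[Si](C)(C)C(C)(C)C)CC(=O)CCc2ccc(OCc3ccccc3)c(OCc3ccccc3)c2)ccc1OCc1ccccc1
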